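Set the two exits of the solid against each other before reckoning any yield.

solid substrate 0.10 M; reagent 1.30 equiv; protic impurity 0.0500 M; time 80 min

    dissolved substrate + reagent → target (k1 = 0.0887 /M/s)
    2 dissolved substrate → side product (k2 = 0.0114 /M/s)
    solid substrate + protic impurity → quenched substrate (k3 = 0.522 /M/s)
    solid substrate ⇌ dissolved substrate, rate k4*(cs4 - [dissolved substrate]) while solid is left; crystals form when [dissolved substrate] > cs4 (cs4 = 0.078 M, k4 = 0.00119 /s)

- a species is counted by the solid substrate in it: one side product counts as two
- for a step with 2 of a species take k times the square, and two of it per event
- given per volume of solution although it is solid: solid substrate
- at the start none of the solid substrate is in solution
- what has only dissolved of solid substrate counts as not reacted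
- the reaction counts as stopped when no species that holds the solid substrate changes by six tenths of a point or more over the second half of the time
- run time (flask): 80 min

- which holds at 80 min: what has brought the reaction to rest, or that it has not come to rest (for what has run out or reacted, a solid counts together with what of it has only dissolved) (forward and back rates have come level / all of the solid substrate has reacted / the reagent has run out first / it is still moving)
- amount of target at 80 min, in percent of the solid substrate charged

1. At the start of the flask, in fractions of the solid charge, quenching takes solid at 1.57 /min and dissolution takes it at 0.0557 /min. Quenching therefore leads by a factor of 28.1.

2. Quenching slows as both partners fall. With half the impurity gone, the impurity contributes a factor of 0.5 and the solid, counting what quenching has taken, a factor of 0.750, so with dissolution held at its starting rate the lead is still about 10.5.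

3. Suppose the impurity takes its whole charge, 50.0% of the solid charge. That leaves 50.0%, the open share: the part of the charge that reaches solution.

4. To test this, divide quenching by dissolution so that time drops out, and sum over the open share with dissolution held at its starting rate. This estimate puts the impurity surviving the solid near 0.0443% of its own charge, which supports the supposition.

5. At that starting rate, the open share needs about 8.98 min to dissolve, less than the 80 min allowed. The reagent charge of 1.30 equiv also exceeds the open share. We therefore expect the solid to be used up, with target just under the open share; the side product makes up the gap, and we leave it unreckoned.

6. The forecast says all of the solid substrate has reacted and 49%, holding of the impurity that “It takes 50% of the charge”.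

7. At 80.0 min the flask gives 49.2% target, and all of the solid substrate has reacted. Side product stands at 0.844%, and the open share less that amount is 49.2%.

8. The neighbour flask is the same flask with 0.330 equiv of reagent, below the open share, so we take reagent as the limiting reagent there. We expect target near that charge, with 17.0% of the solid charge going elsewhere. That neighbour flask gives 32.4% target, 13.2% side product and 4.40% dissolved substrate, with 1.8% of its reagent left.

The constants used here belong to no real substance; the result is computed.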